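**Plan**

Numbering (plakortolide skeleton): C1 lactone C=O, C3 and C6 the two peroxide carbons, C4 the quaternary carbon bearing the lactone oxygen, C8 the side-chain methine, C16 benzylic; ring A = 1,2-dioxane, ring B = γ-lactone.
Retrosynthesis: cut C11=C12 (Julia–Kocienski), then the O–C4 bond of ring B (hydroacyloxylation of a C4=C5 alkene by the C1 ester), then both peroxide C–O bonds at C3 and C6 (singlet-oxygen [4+2]), then C4–C5 of the (3E,5E)-diene (Negishi coupling of a citronellal-derived alkenylalane with an α-silyl iodopentenoate).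
Forward: the open-chain diene ester is assembled first; ring A arises by cycloaddition; ring B closes second onto the C4=C5 bond that the cycloaddition leaves inside ring A next to the C3 ester arm; the styryl-diene tail is added last.
Stereochemistry: C8 comes from (R)-citronellal; a temporary silicon-bearing stereocentre at C2 (catalytic asymmetric Si–H insertion) steers singlet oxygen to one diene face; the suprafacial addition sets C3 and C6 together; C4 follows from the enforced cis ring fusion; silicon is then removed by fluoride.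

Key step: step 11

Remarks:
- Step 5 is written for Rh2(S-DOSP)4; its antipode Rh2(R-DOSP)4 is used instead if the sense of Si–H insertion on this substrate turns out opposite, so that the (2R)-silane 8 results.
- (4E)-5-Phenylpent-4-en-1-ol 21 is taken as a catalogue compound.
- Co(salen) stands for N,N'-bis(3,5-di-tert-butylsalicylidene)-1,2-cyclohexanediaminocobalt (divalent cobalt).

Step 1
Reactants: 1 pent-3-yn-1-ol
Product: 3 (3E)-4-iodopent-3-en-1-ol, via alkenylzirconocene 2 (not isolated)
Conditions: Cp2Zr(H)Cl (2.5 equiv), THF, rt then 40 °C; I2, 0 °C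
Reagents that add atoms: iodine, II
Why: Schwartz syn-hydrozirconation with excess hydride equilibrates zirconium to the alkyne carbon next to the methyl group, and iodinolysis with retention should give the (E)-alkenyl iodide in which the methyl group is cis to the chain.

Step 2
Reactants: 3 (3E)-4-iodopent-3-en-1-ol
Product: 5 (3E)-4-iodopent-3-enoic acid, via (3E)-4-iodopent-3-enal 4 (not isolated)
Conditions: TEMPO (20 mol%), PhI(OAc)2 (2.2 equiv), MeCN/H2O 1:1, rt
Reagents that add atoms: water, O
Why: oxoammonium-catalysed (TEMPO) oxidation takes the primary alcohol through the aldehyde hydrate to the acid under near-neutral conditions that should leave the alkenyl iodide and the β,γ-position of the double bond unchanged.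

Step 3
Reactants: 5 (3E)-4-iodopent-3-enoic acid
Product: 6 methyl (3E)-4-iodopent-3-enoate
Conditions: Me3SiCHN2, PhMe/MeOH 4:1, 0 °C
Reagents that add atoms: trimethylsilyldiazomethane, C[Si](C)(C)C=[N+]=[N-]
Why: O-methylation of the acid by the diazomethane equivalent needs no base, so the double bond cannot move into conjugation.

Step 4
Reactants: 6 methyl (3E)-4-iodopent-3-enoate
Product: 7 methyl (3E)-2-diazo-4-iodopent-3-enoate
Conditions: 4-acetamidobenzenesulfonyl azide, DBU, MeCN, 0 °C; used at once
Reagents that add atoms: 4-acetamidobenzenesulfonyl azide, CC(=O)Nc1ccc(cc1)S(=O)(=O)N=[N+]=[N-]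
Why: Regitz diazo transfer to the doubly activated (ester and vinyl) C2 methylene is the standard entry to vinyldiazoacetates.

Step 5
Reactants: 7 methyl (3E)-2-diazo-4-iodopent-3-enoate
Product: 8 methyl (2R,3E)-2-[dimethyl(phenyl)silyl]-4-iodopent-3-enoate
Conditions: Rh2(S-DOSP)4 (1 mol%), PhMe2SiH (2 equiv), pentane, −78 °C, slow addition of 7
Reagents that add atoms: dimethylphenylsilane, C[SiH](C)c1ccccc1
Why: enantioselective insertion of the rhodium vinylcarbenoid into the Si–H bond (donor/acceptor carbenoid chemistry of chiral dirhodium prolinates) creates the C2 stereocentre under catalyst control.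

Step 6
Reactants: 9 (R)-citronellal [(3R)-3,7-dimethyloct-6-enal]
Product: 10 (4R)-4,8-dimethylnon-7-en-1-yne
Conditions: dimethyl (1-diazo-2-oxopropyl)phosphonate, K2CO3, MeOH, 0 °C to rt
Reagents that add atoms: dimethyl (1-diazo-2-oxopropyl)phosphonate, CC(=O)C(=[N+]=[N-])P(=O)(OC)OC
Why: Ohira–Bestmann homologation turns the aldehyde into the terminal alkyne (future C5 and C6), and the stereocentre (future C8) is β to the carbonyl and cannot epimerise.

Step 7
Reactants: 10 (4R)-4,8-dimethylnon-7-en-1-yne
Product: 12 (4R)-4-methylhept-6-yn-1-ol, via (4R)-4-methylhept-6-ynal 11 (not isolated)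
Conditions: O3, CH2Cl2/MeOH, −78 °C, stopped at the first blue tinge; NaBH4, −78 °C to rt
Reagents that add atoms: ozone, [O-][O+]=O
Why: ozonolysis cleaves the electron-rich trisubstituted alkene much faster than the terminal alkyne, and borohydride reduces the peroxidic intermediates and the aldehyde in the same flask.

Step 8
Reactants: 12 (4R)-4-methylhept-6-yn-1-ol
Product: 13 tert-butyl{[(4R)-4-methylhept-6-yn-1-yl]oxy}diphenylsilane
Conditions: TBDPSCl, imidazole, DMF, rt
Reagents that add atoms: tert-butyl(chloro)diphenylsilane, CC(C)(C)[Si](Cl)(c1ccccc1)c1ccccc1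
Why: silylation of the primary alcohol gives an ether that should withstand AlMe3, singlet oxygen and the cobalt hydride step and that leaves with fluoride together with the C2 silyl group.

Step 9
Reactants: 13 tert-butyl{[(4R)-4-methylhept-6-yn-1-yl]oxy}diphenylsilane, 8 methyl (2R,3E)-2-[dimethyl(phenyl)silyl]-4-iodopent-3-enoate
Product: 15 methyl (2R,3E,5E,8R)-11-[(tert-butyldiphenylsilyl)oxy]-2-[dimethyl(phenyl)silyl]-4,6,8-trimethylundeca-3,5-dienoate, via alkenylalane 14 (not isolated)
Conditions: AlMe3 (2 equiv), Cp2ZrCl2 (25 mol%), CH2Cl2, 0 °C to rt; volatiles removed in vacuo; 8, ZnCl2 (0.5 equiv), Pd(PPh3)4 (5 mol%), THF, rt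
Reagents that add atoms: trimethylaluminium, C[Al](C)C
Why: zirconium-catalysed syn-carboalumination (Negishi) puts the methyl group on C6 and aluminium on C5 with (E) geometry, and palladium/zinc co-catalysed Negishi coupling with iodide 8 forms C4–C5 with retention at both alkenes, so the (3E,5E)-diene is obtained without reaction at C2.

Step 10
Reactants: 15 methyl (2R,3E,5E,8R)-11-[(tert-butyldiphenylsilyl)oxy]-2-[dimethyl(phenyl)silyl]-4,6,8-trimethylundeca-3,5-dienoate
Product: 16 methyl (2R)-2-[(3R,6R)-6-{(2R)-5-[(tert-butyldiphenylsilyl)oxy]-2-methylpentyl}-4,6-dimethyl-3,6-dihydro-1,2-dioxin-3-yl]-2-[dimethyl(phenyl)silyl]acetate (H-3 and the C6 methyl cis)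
Conditions: O2, tetraphenylporphyrin (1 mol%), visible light, CH2Cl2, −30 °C
Reagents that add atoms: oxygen, O=O
Why: the concerted suprafacial [4+2] cycloaddition of singlet oxygen to the s-cis (3E,5E)-diene bridges C3 and C6 with H-3 and the C6 methyl cis, and the face is chosen by C2, whose C–H bond eclipses C3=C4 to avoid allylic 1,3-strain with the C4 methyl so that oxygen should enter anti to the bulky, electron-releasing C–Si bond (the anti selectivity known for electrophiles and allylsilanes).

Step 11
Reactants: 16 methyl (2R)-2-[(3R,6R)-6-{(2R)-5-[(tert-butyldiphenylsilyl)oxy]-2-methylpentyl}-4,6-dimethyl-3,6-dihydro-1,2-dioxin-3-yl]-2-[dimethyl(phenyl)silyl]acetate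
Product: 17 (3R,4aS,7R,7aR)-3-{(2R)-5-[(tert-butyldiphenylsilyl)oxy]-2-methylpentyl}-7-[dimethyl(phenyl)silyl]-3,4a-dimethyltetrahydro-3H-furo[3,2-c][1,2]dioxin-6(4H)-one (cis-fused peroxylactone)
Conditions: Co(salen) (5 mol%), N-fluoro-2,4,6-trimethylpyridinium tetrafluoroborate (2 equiv), (Me2SiH)2O (2 equiv), PhCF3, 0 °C to rt, argon
Reagents that add atoms: none
Why: The mechanism is a hydrogen-atom-transfer radical–polar crossover: Co(salen) is oxidised by the N-fluoropyridinium salt, the silane converts the trivalent cobalt fluoride into a cobalt hydride, this delivers a hydrogen atom to C5 of the C4=C5 bond, the tertiary C4 radical is captured and oxidised to a tetravalent alkylcobalt, the carbonyl oxygen of the C1 ester displaces cobalt at C4, and the collidine released from the oxidant removes the methyl group from the lactonium ion. The closest known reaction type is the Co(salen)-catalysed Markovnikov hydroacyloxylation of unactivated alkenes by tethered carboxylic acids and esters (Mukaiyama-type hydrogen atom transfer). Ring B closes in the 5-exo mode with respect to the C4=C5 bond, C5 ending outside the lactone. The new quaternary stereocentre C4 is controlled by C3, because the two-atom arm C2–C1 hangs from C3 on one face of ring A and its oxygen can reach C4 only on that face, so the cis ring fusion and hence (4S) should result whatever the geometry of the radical or cation. The step needs Markovnikov regiochemistry, secured by the trisubstituted alkene (tertiary radical at C4 against secondary at C5), and it needs the O–O bond to survive, which rests on fast capture of the C4 radical by cobalt and on ring A holding the radical orbital away from the O–O axis so that epoxide-forming fragmentation is geometrically disfavoured. Should the β-silyl lactonium ion lose silicon instead of methyl, protonation and demethylation lead to lactone 18, the intermediate of the next step.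

Step 12
Reactants: 17 (3R,4aS,7R,7aR)-3-{(2R)-5-[(tert-butyldiphenylsilyl)oxy]-2-methylpentyl}-7-[dimethyl(phenyl)silyl]-3,4a-dimethyltetrahydro-3H-furo[3,2-c][1,2]dioxin-6(4H)-one
Product: 19 (3R,4aS,7aS)-3-[(2R)-5-hydroxy-2-methylpentyl]-3,4a-dimethyltetrahydro-3H-furo[3,2-c][1,2]dioxin-6(4H)-one, via silyl ether lactone 18 (not isolated)
Conditions: Bu4NF (3 equiv), AcOH (3 equiv), THF, 0 °C to rt
Reagents that add atoms: none
Why: fluoride-induced protodesilylation of the α-silyl lactone removes the stereochemical relay from C2 and the same reagent then cleaves the silyl ether, while any reversible opening of the β-peroxy lactone enolate to a butenolide hydroperoxide can only close again to the same cis-fused bicycle because C4 is fixed.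

Step 13
Reactants: 19 (3R,4aS,7aS)-3-[(2R)-5-hydroxy-2-methylpentyl]-3,4a-dimethyltetrahydro-3H-furo[3,2-c][1,2]dioxin-6(4H)-one
Product: 20 (4R)-5-[(3R,4aS,7aS)-3,4a-dimethyl-6-oxotetrahydro-3H-furo[3,2-c][1,2]dioxin-3(4H)-yl]-4-methylpentanal
Conditions: Dess–Martin periodinane, NaHCO3, CH2Cl2, 0 °C to rt
Reagents that add atoms: none
Why: Dess–Martin oxidation of the primary alcohol runs under buffered, non-basic conditions that should leave the peroxide and the lactone untouched.

Step 14
Reactants: 21 (4E)-5-phenylpent-4-en-1-ol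
Product: 22 1-phenyl-5-{[(4E)-5-phenylpent-4-en-1-yl]sulfanyl}-1H-tetrazole
Conditions: 1-phenyl-1H-tetrazole-5-thiol, PPh3, DIAD, THF, 0 °C to rt
Reagents that add atoms: 1-phenyl-1H-tetrazole-5-thiol, Sc1nnnn1-c1ccccc1
Why: Mitsunobu thioetherification of the primary alcohol with the acidic tetrazole thiol.

Step 15
Reactants: 22 1-phenyl-5-{[(4E)-5-phenylpent-4-en-1-yl]sulfanyl}-1H-tetrazole
Product: 23 1-phenyl-5-{[(4E)-5-phenylpent-4-en-1-yl]sulfonyl}-1H-tetrazole
Conditions: (NH4)6Mo7O24·4H2O (10 mol%), 30% H2O2, EtOH, 0 °C to rt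
Reagents that add atoms: hydrogen peroxide, OO
Why: molybdate-catalysed peroxide oxidation takes the sulfide to the sulfone, the styrene being a poor substrate for the peroxomolybdate.

Step 16
Reactants: 20 (4R)-5-[(3R,4aS,7aS)-3,4a-dimethyl-6-oxotetrahydro-3H-furo[3,2-c][1,2]dioxin-3(4H)-yl]-4-methylpentanal, 23 1-phenyl-5-{[(4E)-5-phenylpent-4-en-1-yl]sulfonyl}-1H-tetrazole
Product: 24 (3R,4aS,7aS)-3,4a-dimethyl-3-[(2R,5E,9E)-2-methyl-10-phenyldeca-5,9-dien-1-yl]tetrahydro-3H-furo[3,2-c][1,2]dioxin-6(4H)-one (target, CNP0365311.2)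
Conditions: 23 (1.3 equiv), KHMDS (1.25 equiv), DME, −60 °C; then 20, −60 °C to rt
Reagents that add atoms: none
Why: Julia–Kocienski olefination, in which the pre-formed sulfonyl anion adds to the aldehyde faster than it can enolise the lactone and the Smiles rearrangement with loss of SO2 should give the (E)-C11=C12 alkene favoured by the phenyltetrazolyl sulfone with potassium in DME.

**Compound list**

1 | pent-3-yn-1-ol | CC#CCCO | starting material
2 | alkenylzirconocene from hydrozirconation of 1 (C4–Zr, zirconium alkoxide at O) | C/C(=C\CCO[Zr](Cl)(C1C=CC=C1)C1C=CC=C1)[Zr](Cl)(C1C=CC=C1)C1C=CC=C1 | intermediate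
3 | (3E)-4-iodopent-3-en-1-ol | OCC/C=C(\C)I | intermediate
4 | (3E)-4-iodopent-3-enal | O=CC/C=C(\C)I | intermediate
5 | (3E)-4-iodopent-3-enoic acid | OC(=O)C/C=C(\C)I | intermediate
6 | methyl (3E)-4-iodopent-3-enoate | COC(=O)C/C=C(\C)I | intermediate
7 | methyl (3E)-2-diazo-4-iodopent-3-enoate | COC(=O)C(=[N+]=[N-])/C=C(\C)I | intermediate
8 | methyl (2R,3E)-2-[dimethyl(phenyl)silyl]-4-iodopent-3-enoate | COC(=O)[C@H]([Si](C)(C)c1ccccc1)/C=C(\C)I | intermediate
9 | (R)-citronellal, (3R)-3,7-dimethyloct-6-enal | C[C@H](CCC=C(C)C)CC=O | starting material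
10 | (4R)-4,8-dimethylnon-7-en-1-yne | C[C@H](CCC=C(C)C)CC#C | intermediate
11 | (4R)-4-methylhept-6-ynal | C[C@H](CCC=O)CC#C | intermediate
12 | (4R)-4-methylhept-6-yn-1-ol | C[C@H](CCCO)CC#C | intermediate
13 | tert-butyl{[(4R)-4-methylhept-6-yn-1-yl]oxy}diphenylsilane | C[C@H](CCCO[Si](c1ccccc1)(c1ccccc1)C(C)(C)C)CC#C | intermediate
14 | dimethyl{(1E,4R)-7-[(tert-butyldiphenylsilyl)oxy]-2,4-dimethylhept-1-en-1-yl}alumane | C[Al](C)/C=C(\C)C[C@H](C)CCCO[Si](c1ccccc1)(c1ccccc1)C(C)(C)C | intermediate
15 | methyl (2R,3E,5E,8R)-11-[(tert-butyldiphenylsilyl)oxy]-2-[dimethyl(phenyl)silyl]-4,6,8-trimethylundeca-3,5-dienoate | COC(=O)[C@H]([Si](C)(C)c1ccccc1)/C=C(\C)/C=C(\C)C[C@H](C)CCCO[Si](c1ccccc1)(c1ccccc1)C(C)(C)C | intermediate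
16 | methyl (2R)-2-[(3R,6R)-6-{(2R)-5-[(tert-butyldiphenylsilyl)oxy]-2-methylpentyl}-4,6-dimethyl-3,6-dihydro-1,2-dioxin-3-yl]-2-[dimethyl(phenyl)silyl]acetate | COC(=O)[C@H]([Si](C)(C)c1ccccc1)[C@@H]1OO[C@](C)(C[C@H](C)CCCO[Si](c2ccccc2)(c2ccccc2)C(C)(C)C)C=C1C | intermediate
17 | (3R,4aS,7R,7aR)-3-{(2R)-5-[(tert-butyldiphenylsilyl)oxy]-2-methylpentyl}-7-[dimethyl(phenyl)silyl]-3,4a-dimethyltetrahydro-3H-furo[3,2-c][1,2]dioxin-6(4H)-one | C[C@H](CCCO[Si](c1ccccc1)(c1ccccc1)C(C)(C)C)C[C@]1(C)C[C@]2(C)OC(=O)[C@H]([Si](C)(C)c3ccccc3)[C@@H]2OO1 | intermediate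
18 | (3R,4aS,7aS)-3-{(2R)-5-[(tert-butyldiphenylsilyl)oxy]-2-methylpentyl}-3,4a-dimethyltetrahydro-3H-furo[3,2-c][1,2]dioxin-6(4H)-one | C[C@H](CCCO[Si](c1ccccc1)(c1ccccc1)C(C)(C)C)C[C@]1(C)C[C@]2(C)OC(=O)C[C@@H]2OO1 | intermediate
19 | (3R,4aS,7aS)-3-[(2R)-5-hydroxy-2-methylpentyl]-3,4a-dimethyltetrahydro-3H-furo[3,2-c][1,2]dioxin-6(4H)-one | C[C@H](CCCO)C[C@]1(C)C[C@]2(C)OC(=O)C[C@@H]2OO1 | intermediate
20 | (4R)-5-[(3R,4aS,7aS)-3,4a-dimethyl-6-oxotetrahydro-3H-furo[3,2-c][1,2]dioxin-3(4H)-yl]-4-methylpentanal | C[C@H](CCC=O)C[C@]1(C)C[C@]2(C)OC(=O)C[C@@H]2OO1 | intermediate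
21 | (4E)-5-phenylpent-4-en-1-ol | OCCC/C=C/c1ccccc1 | starting material
22 | 1-phenyl-5-{[(4E)-5-phenylpent-4-en-1-yl]sulfanyl}-1H-tetrazole | C(CC/C=C/c1ccccc1)Sc1nnnn1-c1ccccc1 | intermediate
23 | 1-phenyl-5-{[(4E)-5-phenylpent-4-en-1-yl]sulfonyl}-1H-tetrazole | O=S(=O)(CCC/C=C/c1ccccc1)c1nnnn1-c1ccccc1 | intermediate
24 | (3R,4aS,7aS)-3,4a-dimethyl-3-[(2R,5E,9E)-2-methyl-10-phenyldeca-5,9-dien-1-yl]tetrahydro-3H-furo[3,2-c][1,2]dioxin-6(4H)-one | C[C@H](CC/C=C/CC/C=C/c1ccccc1)C[C@]1(C)C[C@]2(C)OC(=O)C[C@@H]2OO1 | target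

**Step count**

Total: 16 steps. Longest linear sequence: 11 steps (steps 1–5, 9–13 and 16, from pent-3-yn-1-ol); the citronellal branch reaches the target in 9 steps.

**Steps most likely to fail**

Step 10 (singlet-oxygen cycloaddition). Hydrogen abstraction from the C4 and C6 methyl groups (ene pathway) may compete with the [4+2] addition, because the inside methyl at C6 disfavours the s-cis diene. Oxygen may also approach syn to silicon if the allylic-strain bias is weaker than expected. The two facial adducts differ at the adjacent centres C2 and C3 and are expected to be separable, but the fallback changes the approach from substrate-directed induction to resolution on silicon-free material. It sets out from ester 6 and alkyne 13. Carboalumination of 13 to alane 14 and coupling with 6 under the conditions of step 9 gives methyl (3E,5E,8R)-11-[(tert-butyldiphenylsilyl)oxy]-4,6,8-trimethylundeca-3,5-dienoate F1. Photooxygenation as in step 10 gives methyl 2-[(3S,6R)-6-{(2R)-5-[(tert-butyldiphenylsilyl)oxy]-2-methylpentyl}-4,6-dimethyl-3,6-dihydro-1,2-dioxin-3-yl]acetate F2 together with its (3R,6S) ring isomer. An esterase (pig liver esterase, pH 7 buffer) should hydrolyse only one of the two, so that they part as acid and ester; if the wanted ring is the one hydrolysed it is obtained as 2-[(3S,6R)-6-{(2R)-5-[(tert-butyldiphenylsilyl)oxy]-2-methylpentyl}-4,6-dimethyl-3,6-dihydro-1,2-dioxin-3-yl]acetic acid F3. Whichever form carries the (3S,6R) ring is submitted to the conditions of step 11, which should give silyl ether lactone 18, where the route is rejoined.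

Step 11 (cobalt hydride lactonisation). Divalent cobalt may cleave or isomerise the peroxide, and hydrogen-atom transfer to the hindered C5 between two fully substituted carbons may be slow. The fallback replaces the radical–polar crossover by polar iodolactonisation followed by radical deiodination. It sets out from 16. Iodine in MeCN (0 °C to rt, dark) should give, by anti addition with loss of iodomethane, (3R,4S,4aR,7R,7aR)-3-{(2R)-5-[(tert-butyldiphenylsilyl)oxy]-2-methylpentyl}-7-[dimethyl(phenyl)silyl]-4-iodo-3,4a-dimethyltetrahydro-3H-furo[3,2-c][1,2]dioxin-6(4H)-one F4 (iodine at C5 trans to the lactone oxygen). Bu3SnH with Et3B/air in toluene at 0 °C then removes iodine and returns to 17.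

Step 9 (carboalumination and coupling). Enolisation at C2 of the α-silyl ester by aluminium or zinc species may erode its configuration, and residual AlMe3 may add to the ester. The fallback installs silicon after the coupling. It sets out from ester 6 and alkyne 13. Coupling of alane 14 with 6 gives the diene ester F1 described above. Diazo transfer as in step 4 gives methyl (3E,5E,8R)-11-[(tert-butyldiphenylsilyl)oxy]-2-diazo-4,6,8-trimethylundeca-3,5-dienoate F5. Si–H insertion under the conditions of step 5 then returns to 15.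

**Further compounds**

F1 | step 10 | methyl (3E,5E,8R)-11-[(tert-butyldiphenylsilyl)oxy]-4,6,8-trimethylundeca-3,5-dienoate | COC(=O)C/C=C(\C)/C=C(\C)C[C@H](C)CCCO[Si](c1ccccc1)(c1ccccc1)C(C)(C)C
F2 | step 10 | methyl 2-[(3S,6R)-6-{(2R)-5-[(tert-butyldiphenylsilyl)oxy]-2-methylpentyl}-4,6-dimethyl-3,6-dihydro-1,2-dioxin-3-yl]acetate | COC(=O)C[C@@H]1OO[C@](C)(C[C@H](C)CCCO[Si](c2ccccc2)(c2ccccc2)C(C)(C)C)C=C1C
F3 | step 10 | 2-[(3S,6R)-6-{(2R)-5-[(tert-butyldiphenylsilyl)oxy]-2-methylpentyl}-4,6-dimethyl-3,6-dihydro-1,2-dioxin-3-yl]acetic acid | OC(=O)C[C@@H]1OO[C@](C)(C[C@H](C)CCCO[Si](c2ccccc2)(c2ccccc2)C(C)(C)C)C=C1C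
F4 | step 11 | (3R,4S,4aR,7R,7aR)-3-{(2R)-5-[(tert-butyldiphenylsilyl)oxy]-2-methylpentyl}-7-[dimethyl(phenyl)silyl]-4-iodo-3,4a-dimethyltetrahydro-3H-furo[3,2-c][1,2]dioxin-6(4H)-one | C[C@H](CCCO[Si](c1ccccc1)(c1ccccc1)C(C)(C)C)C[C@]1(C)[C@@H](I)[C@]2(C)OC(=O)[C@H]([Si](C)(C)c3ccccc3)[C@@H]2OO1
F5 | step 9 | methyl (3E,5E,8R)-11-[(tert-butyldiphenylsilyl)oxy]-2-diazo-4,6,8-trimethylundeca-3,5-dienoate | COC(=O)C(=[N+]=[N-])/C=C(\C)/C=C(\C)C[C@H](C)CCCO[Si](c1ccccc1)(c1ccccc1)C(C)(C)C
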